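A direct plan would take L-alanine-derived (S)-2-(dibenzylamino)propanal (A1) by chelation-controlled allylation to the syn amino alcohol A2, extend the chain to a 1,5-amino ketone, close the piperidine by reductive amination, and oxidise and protect to N-Cbz-azimic acid (A3), which would be cyclodimerised by double macrolactonisation to A4 and deprotected.
Its weakest steps would be: the allylation of A1, since N,N-dibenzylamino aldehydes chelate poorly, favour the anti product and are configurationally labile; the macrodilactonisation of A3, since its ring-closing bonds would be esters of an axial hydroxyl flanked by methyl and N-carbamate, made twice at high dilution against oligomers; and the oxidation-level and protecting-group shuffle (three alcohol oxidations, benzyl off, Cbz on and off), which would add length but no complexity.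

The new route rests on cutting the two Cα=Cβ bonds of the acyl chains instead of the two ester C–O bonds, while both piperidines are still open. Azimine's 22-membered perimeter, (O–C3–C4–C5–C6–(CH2)5–CO)2, contains neither N1 nor C2, which only bridge C3 and C6; an open-chain acrylate carrying just the C2/C3 stereodiad can therefore be cyclodimerised head-to-tail by acrylate/terminal-alkene cross-metathesis. This one operation closes the macrocycle from two identical monomers whose ester bonds were made early on an unhindered carbinol. One final hydrogenation then forms both N1–C6 bonds and both C6 stereocentres. No amino-aldehyde addition, macrolactonisation or protecting-group round trip remains.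

Key step: step 7

Remarks: piperidine atoms are labelled as in azimic acid (N1, C2 methyl-bearing, C3 oxygen-bearing, C6 chain-bearing) at every stage. It is assumed that the D-fructose-derived Shi ketone would epoxidise the (E)-alkene of 4 to the (4R,5R)-epoxide, as it does other trans-disubstituted alkenes.

Step 1
Reactants: 1 but-3-en-2-ol (racemic); 2 triethyl orthoacetate
Product: 4 ethyl (E)-hex-4-enoate, via ketene acetal 3 (not isolated)
Conditions: 2 (4 equiv), EtCO2H (cat.), 140 °C, EtOH distilled off
Reagents that add atoms: none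
Why: Johnson–Claisen rearrangement, in which the mixed ketene acetal 3 should undergo a chair [3,3]-sigmatropic shift with the methyl group equatorial, giving the (E)-alkene and the ester chain in one step while the stereocentre of 1 is destroyed, so racemic 1 suffices.

Step 2
Reactants: 4 ethyl (E)-hex-4-enoate
Product: 7 (5S)-5-[(1R)-1-hydroxyethyl]oxolan-2-one, via epoxy ester 5 (not isolated), via epoxy acid 6 (not isolated)
Conditions: D-fructose-derived Shi ketone (0.3 equiv), Oxone (2KHSO5·KHSO4·K2SO4), K2CO3, Bu4NHSO4 (cat.), MeCN/CH2(OMe)2/aq. Na2B4O7 buffer, 0 °C; extractive work-up; then LiOH, THF/H2O, 0 °C; then 1 M HCl to pH 2, rt; continuous extraction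
Reagents that add atoms: potassium peroxymonosulfate, [K+].[O-]S(=O)(=O)OO; lithium hydroxide, [Li+].[OH-]
Why: Shi asymmetric epoxidation (chiral dioxirane, spiro transition state) should set both future stereocentres under reagent control, and the freed carboxylic acid then opens the epoxide 5-exo with inversion at C4, so the (4R,5R)-epoxide should give the erythro (5S,1'R) hydroxy lactone with its two oxygens differentiated (any diastereomer arising from (Z)-4 would be removed here).

Step 3
Reactants: 7 (5S)-5-[(1R)-1-hydroxyethyl]oxolan-2-one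
Product: 8 (5S)-5-[(1S)-1-azidoethyl]oxolan-2-one
Conditions: PPh3, DIAD, (PhO)2P(O)N3 (1.5 equiv each), THF, 0 °C → rt; product handled in solution
Reagents that add atoms: diphenylphosphoryl azide, [N-]=[N+]=NP(=O)(Oc1ccccc1)Oc1ccccc1
Why: Mitsunobu azidation, an SN2 displacement that should invert the carbinol centre to (S) and so turn the erythro dioxygen pattern into the syn 1,2-azido alcohol of C2/C3, the acylated ring oxygen being too poor a neighbouring group to interfere.

Step 4
Reactants: 8 (5S)-5-[(1S)-1-azidoethyl]oxolan-2-one
Product: 10 tert-butyl N-[(1S)-1-[(2S)-5-oxooxolan-2-yl]ethyl]carbamate, via amino lactone 9 (not isolated)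
Conditions: H2 (1 atm), 10% Pd/C, Boc2O (1.3 equiv), EtOAc, rt
Reagents that add atoms: di-tert-butyl dicarbonate, CC(C)(C)OC(=O)OC(=O)OC(C)(C)C
Why: Catalytic hydrogenation of the azide with in situ carbamate formation, in which capture of amine 9 by Boc2O should outrun its attack on the lactone (which would give the six-membered lactam), leaving both stereocentres untouched.

Step 5
Reactants: 10 tert-butyl N-[(1S)-1-[(2S)-5-oxooxolan-2-yl]ethyl]carbamate; 11 5-bromopent-1-ene
Product: 13 tert-butyl N-[(2S,3S)-3-hydroxy-6-oxoundec-10-en-2-yl]carbamate, via pent-4-enylmagnesium bromide 12 (not isolated)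
Conditions: 11 (2.4 equiv), Mg, THF, rt → 40 °C; then added to 10, THF, −78 °C, 1 h; aq. NH4Cl at −78 °C
Reagents that add atoms: none
Why: Grignard mono-addition to a γ-lactone, in which the first equivalent deprotonates the carbamate and the second gives a magnesium lactolate that should persist at −78 °C until the quench, so the C6 ketone (in equilibrium with its lactol) appears only on work-up and carries the C7–C11 alkenyl chain.

Step 6
Reactants: 13 tert-butyl N-[(2S,3S)-3-hydroxy-6-oxoundec-10-en-2-yl]carbamate
Product: 14 (2S,3S)-2-[(tert-butoxycarbonyl)amino]-6-oxoundec-10-en-3-yl prop-2-enoate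
Conditions: CH2=CHCOCl (1.5 equiv), iPr2NEt (2 equiv), DMAP (5 mol%), CH2Cl2, −20 → 0 °C
Reagents that add atoms: acryloyl chloride, C=CC(=O)Cl
Why: DMAP-catalysed O-acylation of the open-chain secondary alcohol, which should drain the lactol equilibrium because the tertiary hemiketal hydroxyl is far less reactive, forming the future ring ester at normal concentration on an unhindered carbinol.

Step 7
Reactants: 14 (2S,3S)-2-[(tert-butoxycarbonyl)amino]-6-oxoundec-10-en-3-yl prop-2-enoate (two molecules)
Product: 16 (3E,11S,14E,22S)-11,22-bis{(1S)-1-[(tert-butoxycarbonyl)amino]ethyl}-1,12-dioxacyclodocosa-3,14-diene-2,8,13,19-tetrone, via linear head-to-tail dimer 15 (not isolated)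
Conditions: second-generation Hoveyda–Grubbs catalyst (H2IMes)Cl2Ru(=CH-C6H4-2-OiPr) (2 × 5 mol%), 1,4-benzoquinone (10 mol%), CH2Cl2 (0.005 M in 14), 40 °C, argon sparge, 24 h
Reagents that add atoms: none
Why: The ruthenium alkylidene should initiate on the terminal alkene of 14 and, by [2+2]/retro-[2+2] steps (Chauvin mechanism), couple it to the acrylate of a second molecule with loss of ethene to give the linear dimer 15, which closes by the same event at its remaining acrylate and alkene ends. The closest known reaction type is the cross-metathesis of acrylates with terminal alkenes and its use for head-to-tail cyclodimerisation to C2-symmetric macrodiolides. The 22-membered ring is closed by ring-closing metathesis at the unhindered C10=Cα bond, remote from every stereocentre, and no stereocentre is formed (both E-enoate bonds are hydrogenated later). The step needs head-to-tail selectivity, which the substrate secures because the electron-poor acrylate does not homodimerise, while alkene–alkene homodimers stay metathesis-active and are funnelled into the enoate, whose formation is practically irreversible. It also needs the dimer over monomer closure and oligomers: the monomeric product would be a strained 11-membered E-enoate lactone, C4–C5 is saturated so no five- or six-membered ring can be excised, and high dilution favours closure of 15. Any minor enantiomer of 14 would end up mainly in the diastereomeric heterodimer, so 16 should be enantiomerically enriched over 14 after chromatography.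

Step 8
Reactants: 16 (3E,11S,14E,22S)-11,22-bis{(1S)-1-[(tert-butoxycarbonyl)amino]ethyl}-1,12-dioxacyclodocosa-3,14-diene-2,8,13,19-tetrone
Product: 20 (+)-azimine, via saturated bis-carbamate 17 (not isolated), via bis(amino ketone) 18 (not isolated), via bis(cyclic imine) 19 (not isolated)
Conditions: H2 (1 atm), 20% Pd(OH)2/C, EtOAc/AcOH 4:1, rt, 3 h; then HCl (4 M in dioxane, to about 1 M) added to the same vessel, H2 (3 atm), rt, 16 h; filtration; aq. NaHCO3, CH2Cl2
Reagents that add atoms: none
Why: After saturation of both enoates, acidolysis of the Boc groups should free each nitrogen as its ammonium salt (which blocks O-to-N acyl transfer), each nitrogen condenses with its own C6 ketone to a six-membered cyclic iminium ion, and hydrogen adds to each C=N from the face opposite the cis C2 methyl and C3 acyloxy groups, setting C6 and C6' (R) all-cis (double intramolecular reductive amination).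

Compound list
1 | but-3-en-2-ol (racemic) | CC(O)C=C | starting material
2 | triethyl orthoacetate | CC(OCC)(OCC)OCC | starting material
3 | 3-[(1-ethoxyethenyl)oxy]but-1-ene, mixed ketene acetal (not isolated) | C=C(OCC)OC(C)C=C | intermediate
4 | ethyl (E)-hex-4-enoate | C/C=C/CCC(=O)OCC | intermediate
5 | ethyl 3-[(2R,3R)-3-methyloxiran-2-yl]propanoate (not isolated) | C[C@H]1O[C@@H]1CCC(=O)OCC | intermediate
6 | 3-[(2R,3R)-3-methyloxiran-2-yl]propanoic acid (not isolated) | C[C@H]1O[C@@H]1CCC(=O)O | intermediate
7 | (5S)-5-[(1R)-1-hydroxyethyl]oxolan-2-one | C[C@@H](O)[C@@H]1CCC(=O)O1 | intermediate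
8 | (5S)-5-[(1S)-1-azidoethyl]oxolan-2-one | C[C@H](N=[N+]=[N-])[C@@H]1CCC(=O)O1 | intermediate
9 | (5S)-5-[(1S)-1-aminoethyl]oxolan-2-one (not isolated) | C[C@H](N)[C@@H]1CCC(=O)O1 | intermediate
10 | tert-butyl N-[(1S)-1-[(2S)-5-oxooxolan-2-yl]ethyl]carbamate | C[C@H](NC(=O)OC(C)(C)C)[C@@H]1CCC(=O)O1 | intermediate
11 | 5-bromopent-1-ene | BrCCCC=C | starting material
12 | pent-4-enylmagnesium bromide (not isolated) | C=CCCC[Mg]Br | intermediate
13 | tert-butyl N-[(2S,3S)-3-hydroxy-6-oxoundec-10-en-2-yl]carbamate (open form of the lactol) | C[C@H](NC(=O)OC(C)(C)C)[C@@H](O)CCC(=O)CCCC=C | intermediate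
14 | (2S,3S)-2-[(tert-butoxycarbonyl)amino]-6-oxoundec-10-en-3-yl prop-2-enoate | C[C@H](NC(=O)OC(C)(C)C)[C@@H](OC(=O)C=C)CCC(=O)CCCC=C | intermediate
15 | linear head-to-tail dimer: terminal alkene of one unit of 14 joined as an (E)-enoate to the acrylate of a second unit, one acrylate and one terminal alkene remaining (not isolated) | C=CC(=O)O[C@@H](CCC(=O)CCC/C=C/C(=O)O[C@@H](CCC(=O)CCCC=C)[C@H](C)NC(=O)OC(C)(C)C)[C@H](C)NC(=O)OC(C)(C)C | intermediate
16 | (3E,11S,14E,22S)-11,22-bis{(1S)-1-[(tert-butoxycarbonyl)amino]ethyl}-1,12-dioxacyclodocosa-3,14-diene-2,8,13,19-tetrone | C[C@H](NC(=O)OC(C)(C)C)[C@@H]1CCC(=O)CCC/C=C/C(=O)O[C@@H](CCC(=O)CCC/C=C/C(=O)O1)[C@H](C)NC(=O)OC(C)(C)C | intermediate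
17 | (11S,22S)-11,22-bis{(1S)-1-[(tert-butoxycarbonyl)amino]ethyl}-1,12-dioxacyclodocosane-2,8,13,19-tetrone (not isolated) | C[C@H](NC(=O)OC(C)(C)C)[C@@H]1CCC(=O)CCCCCC(=O)O[C@@H](CCC(=O)CCCCCC(=O)O1)[C@H](C)NC(=O)OC(C)(C)C | intermediate
18 | (11S,22S)-11,22-bis[(1S)-1-aminoethyl]-1,12-dioxacyclodocosane-2,8,13,19-tetrone, present as its dihydrochloride (not isolated) | C[C@H](N)[C@@H]1CCC(=O)CCCCCC(=O)O[C@@H](CCC(=O)CCCCCC(=O)O1)[C@H](C)N | intermediate
19 | bis(cyclic imine): the 22-membered diolide in which each nitrogen is condensed with its C6 ketone to a 2-methyl-2,3,4,5-tetrahydropyridine ring, present as the bis(iminium) dichloride (not isolated) | C[C@@H]1N=C2CCCCCC(=O)O[C@H]3CCC(CCCCCC(=O)O[C@H]1CC2)=N[C@H]3C | intermediate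
20 | (+)-azimine (CNP0219883.1) | C[C@@H]1N[C@@H]2CCCCCC(=O)O[C@H]3CC[C@@H](CCCCCC(=O)O[C@H]1CC2)N[C@H]3C | target

Total step count: 8. Longest linear sequence: 8 steps (from but-3-en-2-ol).

Steps most likely to fail

Step 7. Chain growth to oligomers or ruthenium-hydride alkene migration could outrun closure of the linear dimer. The fallback would set out from 13 and come back at 17. Cross-metathesis of 13 with excess benzyl acrylate at ordinary concentration would give benzyl (2E,10S,11S)-11-[(tert-butoxycarbonyl)amino]-10-hydroxy-7-oxododec-2-enoate F1. Hydrogenation over Pd/C would saturate the enoate and cleave the benzyl ester to (10S,11S)-11-[(tert-butoxycarbonyl)amino]-10-hydroxy-7-oxododecanoic acid F2. A Yamaguchi cyclodimerisation of this open-chain hydroxy acid (2,4,6-trichlorobenzoyl chloride, Et3N, then DMAP, toluene, high dilution), whose carbinol is unhindered, would give 17, which would enter step 8 at the HCl stage.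

Step 5. A second addition to the liberated ketone, or attack on the carbamate, could compete with mono-addition. The fallback would set out from 10 and come back at 13. Aminolysis of the lactone with MeNH(OMe)·HCl and iPrMgCl would give the Weinreb amide tert-butyl N-[(2S,3S)-3-hydroxy-6-[methoxy(methyl)amino]-6-oxohexan-2-yl]carbamate F3. Silylation (Et3SiCl, imidazole) would give tert-butyl N-[(2S,3S)-6-[methoxy(methyl)amino]-6-oxo-3-[(triethylsilyl)oxy]hexan-2-yl]carbamate F4. Addition of 12 would stop at the ketone tert-butyl N-[(2S,3S)-6-oxo-3-[(triethylsilyl)oxy]undec-10-en-2-yl]carbamate F5, and AcOH/THF/H2O would return 13.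

Step 8. Acyl transfer from O3 to the freed nitrogen before cyclisation, or insufficient facial selectivity on the catalyst surface, could erode the final cascade. The fallback would set out from 16 and come back at 20. Compound 17 would be isolated after the neutral hydrogenation and cyclised with nitrogen still acylated: Et3SiH and BF3·OEt2 in CH2Cl2 at −78 °C (N-acyliminium ion reduction, hydride delivered anti to the pseudoaxial C2 methyl) would give N,N'-bis(tert-butoxycarbonyl)azimine F6, from which CF3CO2H would release 20.

Further compounds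
F1 | step 7 | benzyl (2E,10S,11S)-11-[(tert-butoxycarbonyl)amino]-10-hydroxy-7-oxododec-2-enoate | C[C@H](NC(=O)OC(C)(C)C)[C@@H](O)CCC(=O)CCC/C=C/C(=O)OCc1ccccc1
F2 | step 7 | (10S,11S)-11-[(tert-butoxycarbonyl)amino]-10-hydroxy-7-oxododecanoic acid | C[C@H](NC(=O)OC(C)(C)C)[C@@H](O)CCC(=O)CCCCCC(=O)O
F3 | step 5 | tert-butyl N-[(2S,3S)-3-hydroxy-6-[methoxy(methyl)amino]-6-oxohexan-2-yl]carbamate | C[C@H](NC(=O)OC(C)(C)C)[C@@H](O)CCC(=O)N(C)OC
F4 | step 5 | tert-butyl N-[(2S,3S)-6-[methoxy(methyl)amino]-6-oxo-3-[(triethylsilyl)oxy]hexan-2-yl]carbamate | C[C@H](NC(=O)OC(C)(C)C)[C@@H](O[Si](CC)(CC)CC)CCC(=O)N(C)OC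
F5 | step 5 | tert-butyl N-[(2S,3S)-6-oxo-3-[(triethylsilyl)oxy]undec-10-en-2-yl]carbamate | C[C@H](NC(=O)OC(C)(C)C)[C@@H](O[Si](CC)(CC)CC)CCC(=O)CCCC=C
F6 | step 8 | N,N'-bis(tert-butoxycarbonyl)azimine | C[C@@H]1N(C(=O)OC(C)(C)C)[C@@H]2CCCCCC(=O)O[C@H]3CC[C@@H](CCCCCC(=O)O[C@H]1CC2)N(C(=O)OC(C)(C)C)[C@H]3C
A1 | direct plan | (S)-2-(dibenzylamino)propanal | C[C@H](N(Cc1ccccc1)Cc1ccccc1)C=O
A2 | direct plan | (4S,5S)-5-(dibenzylamino)hex-1-en-4-ol | C[C@H](N(Cc1ccccc1)Cc1ccccc1)[C@@H](O)CC=C
A3 | direct plan | N-Cbz-azimic acid, 6-[(2R,5S,6S)-1-[(benzyloxy)carbonyl]-5-hydroxy-6-methylpiperidin-2-yl]hexanoic acid | C[C@@H]1N(C(=O)OCc2ccccc2)[C@H](CCCCCC(=O)O)CC[C@@H]1O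
A4 | direct plan | N,N'-bis(benzyloxycarbonyl)azimine | C[C@@H]1N(C(=O)OCc4ccccc4)[C@@H]2CCCCCC(=O)O[C@H]3CC[C@@H](CCCCCC(=O)O[C@H]1CC2)N(C(=O)OCc4ccccc4)[C@H]3C
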